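The ratio I start from is the equivalents, first nucleophile charged per substrate charged, here 1.05. You asked for a quick number and guess that this small excess is safe, so I will test that by reckoning what is left, not what is made.

| setting | eta | gamma | delta | flask |
|---|---|---|---|---|
| substrate | 0.050 M | 0.20 M | 0.10 M | 0.10 M |
| first nucleophile | 0.105 M | 0.105 M | 0.105 M | 0.105 M |
| solid second nucleophile | 0.20 M | 0.20 M | 0.40 M | 0.200 M |
| remark | run made earlier | run made earlier | run made earlier |  |
| time |  |  |  | 2.0 d |

| run | time / d | substrate / % | target / % | other capture product / % |
|---|---|---|---|---|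
| eta | 0.208 | 23.5 | 76.2 | 0 |
| eta | 0.625 | 1.1 | 97.6 | 0.5 |
| eta | 1.04 | 0.1 | 98.6 | 0.6 |
| eta | 1.67 | 0.5 | 99.7 | 0.6 |
| eta | 2.50 | 0 | 99.6 | 1.6 |
| gamma | 0.500 | 3.5 | 52.2 | 30.4 |
| gamma | 1.04 | 0.4 | 52.0 | 34.7 |
| gamma | 1.25 | 0 | 52.4 | 34.1 |
| gamma | 2.08 | 1.3 | 52.9 | 34.3 |
| gamma | 2.50 | 0 | 53.4 | 35.2 |
| delta | 0.500 | 3.0 | 95.5 | 2.3 |
| delta | 1.04 | 0.6 | 98.1 | 1.8 |
| delta | 1.25 | 0.4 | 96.8 | 2.7 |
| delta | 2.08 | 0.5 | 97.7 | 1.7 |
| delta | 2.50 | 0.2 | 97.7 | 2.2 |

(readings scatter by 0.5 percentage points)

1. the state of affairs at 2.0 d: stopped, and by what, or still going (for what has run out or reacted, a solid counts together with what of it has only dissolved) (it is still moving / forward and back rates have come level / the first nucleophile has run out first / all of the substrate has reacted / the second nucleophile has run out first)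
2. conversion of substrate at 2.0 d
3. amount of target at 2.0 d, in percent of the substrate charged
4. amount of other capture product at 2.0 d, in percent of the substrate charged

- the analysis behind the earlier runs scatters by 0.5 percentage points, standard deviation
- at the start none of the solid second nucleophile is in solution
- a reading or a percentage of target counts all its forms, free or not
- the reaction counts as stopped when no species that holds the substrate changes by six tenths of a point or more over the second half of the time

Gamma has equivalents of 0.525, and its target reads 52.9 % at 2.08 d, so I take one first nucleophile per target and let the equivalents cap the target. In the flask, first nucleophile exceeds substrate, so substrate is the limiting reagent and 4.76 % of the first nucleophile's charge stays over even if every substrate takes one.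

Eta has 23.5 % of its substrate left at 0.208 d, a half-life near 0.0996 d. That is short against 2.0 d, so I expect the flask's substrate to be gone by then. Delta has the same equivalents and twice the solid, and it reads 97.7 % target and 2.2 % other capture product. I commit to those two figures for the flask, which leaves about 6.95 % of the first nucleophile.

The forecast gave all of the substrate has reacted, with conversion 99.9 %, target 97.9 % and other capture product 1.9 %, in the words “target should dominate”. The flask gives all of the substrate has reacted, with conversion >99.9 %, target 97.4 % and other capture product 2.40 %.

    substrate → intermediate (k = 8.20 × 10⁻⁵ s⁻¹)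
    first nucleophile + intermediate → target (k = 0.630 M⁻¹ s⁻¹)
    second nucleophile + intermediate → other capture product (k = 0.0230 M⁻¹ s⁻¹)
    solid second nucleophile ⇌ second nucleophile, rate k4*(cs4 - [second nucleophile]) while solid is left; crystals form when [second nucleophile] > cs4 (solubility = 0.0600 M, k = 3.10 × 10⁻⁵ s⁻¹)
    crystals ⇌ target, rate k5*(cs5 - [target]) while solid is left; crystals form when [target] > cs5 (solubility = 4.70 mM, k = 0.00180 s⁻¹)
    intermediate → side product (k = 5.70 × 10⁻⁵ s⁻¹)

In the flask, the substrate's half-life by its own step, 0.098 d, is short against 2.0 d, and substrate stands at 0.0838 % after 1.00 d. The flask's first nucleophile ends at 7.3 % of its charge, and the equivalents turn that into 97.3 % target, beside the computed 97.4 %. A neighbour flask, charged with 0.063 M of first nucleophile, has equivalents of 0.630, which cap its target at 63.0 %. Computed, that neighbour flask holds 63.0 % target and 32.7 % other capture product, with 0 % of its first nucleophile left.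

The readings are calculated with made-up constants, noise included.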